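**Retrosynthetic overview**
- The target is a 6,8''-biflavone. Unit 1 is acacetin joined through C6; unit 2 is a 5''-hydroxy-7''-methoxy-2''-(4-hydroxyphenyl)chromone joined through C8''. The last operations are O-methylation of the 7''-phenol and removal of four benzyl ethers.
- The strategy rests on the pyranone ring C of unit 2 (O1'', C2'', C3'', C4'', C4a'', C8a''). C4''=O comes from CO, the C3''–C2'' pair with ring B of unit 2 from an arylacetylene, and C4a''/C8a''–O1'' from an ortho-iodophenol on ring A of unit 2. One pot forms C4a''–C4'', C4''–C3'' and O1''–C2''.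
- The iodophenol 12 comes from mono-iodination of a mirror-symmetric 2-aryl-5-benzyloxyresorcinol 11, so the iodine position is unambiguous and the 5''-oxygen is already blocked as a benzyl ether.
- The C6–C8'' biaryl bond is made earlier by Negishi coupling of 6-iodo-5,7-di-O-benzylacacetin 4 with the arylzinc obtained by ortho-lithiation of 1-(benzyloxy)-3,5-bis(methoxymethoxy)benzene 7.
- Ring order: rings A, C and B of unit 1 arrive as acacetin, ring A of unit 2 as phloroglucinol and ring B of unit 2 with the alkyne; ring C of unit 2 is the only ring closed, in step 9.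

Key step: step 9

Assumption: the target is drawn without a descriptor for the C6–C8'' biaryl axis and has no stereocentre, so the route aims at material that is racemic about this axis.

**Step 1**
Reactants: 1 acacetin
Product: 2 7-O-benzylacacetin
Conditions: BnBr (1.1 equiv), K2CO3, acetone, reflux
Reagents that add atoms: benzyl bromide, BrCc1ccccc1
Why: Williamson etherification; the 7-OH is the acidic, unchelated phenol whereas the 5-OH is held in a hydrogen bond to the C4 carbonyl, so mono-benzylation at O7 is expected.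

**Step 2**
Reactants: 2 7-O-benzylacacetin
Product: 3 7-O-benzyl-6-iodoacacetin
Conditions: BnNMe3 ICl2 (1.1 equiv), CaCO3, CH2Cl2/MeOH, rt
Reagents that add atoms: benzyltrimethylammonium dichloroiodate, C[N+](C)(C)Cc1ccccc1.Cl[I-]Cl
Why: Electrophilic aromatic iodination of a 5-hydroxy-7-alkoxyflavone, which should go to C6, the position ortho to the free chelated 5-OH, in preference to C8 or the anisyl ring B.

**Step 3**
Reactants: 3 7-O-benzyl-6-iodoacacetin
Product: 4 5,7-di-O-benzyl-6-iodoacacetin
Conditions: BnBr (2 equiv), K2CO3, nBu4NI (cat.), DMF, 70 °C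
Reagents that add atoms: benzyl bromide, BrCc1ccccc1
Why: Williamson etherification of the chelated 5-OH, which needs a polar solvent and heat but has no competing nucleophilic site.

**Step 4**
Reactants: 5 phloroglucinol
Product: 6 3,5-bis(methoxymethoxy)phenol
Conditions: MOMCl (2.0 equiv), iPr2NEt (2.2 equiv), DMF, 0 °C to rt; chromatographic separation
Reagents that add atoms: chloromethyl methyl ether, COCCl
Why: O-alkylation to MOM acetals; with two equivalents the bis-ether should be the main component of a statistical mixture from a very cheap triol, and it is separated from mono- and tris-ether by chromatography.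

**Step 5**
Reactants: 6 3,5-bis(methoxymethoxy)phenol
Product: 7 1-(benzyloxy)-3,5-bis(methoxymethoxy)benzene
Conditions: BnBr (1.2 equiv), K2CO3, DMF, rt
Reagents that add atoms: benzyl bromide, BrCc1ccccc1
Why: Williamson etherification of the single remaining phenol.

**Step 6**
Reactants: 7 1-(benzyloxy)-3,5-bis(methoxymethoxy)benzene; 4 5,7-di-O-benzyl-6-iodoacacetin
Product: 10 6-[4-(benzyloxy)-2,6-bis(methoxymethoxy)phenyl]-5,7-di-O-benzylacacetin, via aryllithium 8 (not isolated), via arylzinc chloride 9 (not isolated)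
Conditions: 7 (1.6 equiv), n-BuLi (1.5 equiv), THF, 0 °C; ZnCl2 (1.7 equiv), 0 °C to rt; then 4 (1.0 equiv), Pd2(dba)3 (2 mol %), RuPhos (8 mol %), THF/NMP, 75 °C
Reagents that add atoms: none
Why: Directed ortho-metalation at the carbon between the two MOM ethers, transmetalation to zinc and Negishi coupling; a dialkylbiarylphosphine-ligated palladium catalyst is known to join di-ortho-substituted arylzinc chlorides to di-ortho-substituted aryl halides, and keeping n-BuLi below 7 and passing through zinc protects the chromone carbonyl.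

**Step 7**
Reactants: 10 6-[4-(benzyloxy)-2,6-bis(methoxymethoxy)phenyl]-5,7-di-O-benzylacacetin
Product: 11 5-(benzyloxy)-2-(5,7-di-O-benzylacacetin-6-yl)resorcinol
Conditions: HCl (conc., 5 equiv), MeOH/THF, 45 °C
Reagents that add atoms: none
Why: Acid-catalysed acetal exchange removes both MOM ethers, while benzyl ethers, the methyl ether and the chromone are stable to dilute methanolic HCl.

**Step 8**
Reactants: 11 5-(benzyloxy)-2-(5,7-di-O-benzylacacetin-6-yl)resorcinol
Product: 12 5-(benzyloxy)-4-iodo-2-(5,7-di-O-benzylacacetin-6-yl)resorcinol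
Conditions: NIS (1.0 equiv), MeCN/CH2Cl2, −30 to 0 °C, dark
Reagents that add atoms: N-iodosuccinimide, O=C1CCC(=O)N1I
Why: Electrophilic iodination of a phloroglucinol-type ring, which is far more nucleophilic than the carbonyl-deactivated ring A of unit 1; the two open positions are equivalent by symmetry, so one equivalent at low temperature should give a single mono-iodide.

**Step 9**
Reactants: 12 5-(benzyloxy)-4-iodo-2-(5,7-di-O-benzylacacetin-6-yl)resorcinol; 13 carbon monoxide; 14 1-(benzyloxy)-4-ethynylbenzene
Product: 17 5,7,5'',4'''-tetra-O-benzyl-7''-O-demethyl derivative of target 19, via ynone 15 (not isolated), via enaminone 16 (not isolated)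
Conditions: PdCl2(PPh3)2 (5 mol %), CO (20 bar), 14 (1.5 equiv), Et2NH, 100 °C, autoclave
Reagents that add atoms: none
Why: Zerovalent palladium, formed from PdCl2(PPh3)2 under CO and amine, adds oxidatively to the C4a''–I bond of 12, CO inserts to give the aroylpalladium species, and transfer of the acetylide of 14 followed by reductive elimination gives ynone 15, forming C4a''–C4'' and C4''–C3''. Et2NH adds to the β-carbon of 15 to give enaminone 16, and the phenol ortho to the acyl group attacks that carbon and expels the amine, forming O1''–C2'' and closing the pyranone ring C of unit 2 in a 6-endo addition–elimination. The closest known reaction type is the palladium-catalysed carbonylative coupling–cyclisation of ortho-iodophenols with terminal alkynes and CO in a secondary amine to give flavones. No stereocentre is formed. The step needs CO insertion to precede alkynylation, which CO pressure, the absence of copper and the doubly ortho-substituted arylpalladium should secure, and it needs six- over five-membered closure, which the amine adduct enforces because its β-carbon is the only electrophilic site. The ring oxygen is fixed by the substrate, since the other oxygen ortho to the acyl group is benzylated and the second free phenol sits para to it.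

**Step 10**
Reactants: 17 5,7,5'',4'''-tetra-O-benzyl-7''-O-demethyl derivative of target 19
Product: 18 5,7,5'',4'''-tetra-O-benzyl derivative of target 19
Conditions: MeI (3 equiv), K2CO3, DMF, rt to 40 °C
Reagents that add atoms: iodomethane, CI
Why: Williamson O-methylation of the only free phenol, the acidic 7''-OH para to the C4'' carbonyl.

**Step 11**
Reactants: 18 5,7,5'',4'''-tetra-O-benzyl derivative of target 19
Product: 19 target, 6-[5-hydroxy-2-(4-hydroxyphenyl)-7-methoxy-4-oxo-4H-chromen-8-yl]-5,7-dihydroxy-2-(4-methoxyphenyl)-4H-chromen-4-one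
Conditions: H2 (1 atm), 10% Pd/C, THF/MeOH, rt
Reagents that add atoms: none
Why: Catalytic hydrogenolysis of the four aryl benzyl ethers, which is normally much faster than reduction of the chromone C2=C3 bonds and leaves both methyl ethers in place.

**Compound list**
1 | acacetin (5,7-dihydroxy-2-(4-methoxyphenyl)-4H-chromen-4-one) | COc1ccc(-c2cc(=O)c3c(O)cc(O)cc3o2)cc1 | starting material
2 | 7-O-benzylacacetin | COc1ccc(-c2cc(=O)c3c(O)cc(OCc4ccccc4)cc3o2)cc1 | intermediate
3 | 7-O-benzyl-6-iodoacacetin | COc1ccc(-c2cc(=O)c3c(O)c(I)c(OCc4ccccc4)cc3o2)cc1 | intermediate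
4 | 5,7-di-O-benzyl-6-iodoacacetin | COc1ccc(-c2cc(=O)c3c(OCc4ccccc4)c(I)c(OCc4ccccc4)cc3o2)cc1 | intermediate
5 | phloroglucinol | Oc1cc(O)cc(O)c1 | starting material
6 | 3,5-bis(methoxymethoxy)phenol | COCOc1cc(O)cc(OCOC)c1 | intermediate
7 | 1-(benzyloxy)-3,5-bis(methoxymethoxy)benzene | COCOc1cc(OCOC)cc(OCc2ccccc2)c1 | intermediate
8 | [4-(benzyloxy)-2,6-bis(methoxymethoxy)phenyl]lithium (formed in the flask) | [Li]c1c(OCOC)cc(OCc2ccccc2)cc1OCOC | intermediate
9 | [4-(benzyloxy)-2,6-bis(methoxymethoxy)phenyl]zinc chloride (formed in the flask) | Cl[Zn]c1c(OCOC)cc(OCc2ccccc2)cc1OCOC | intermediate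
10 | 6-[4-(benzyloxy)-2,6-bis(methoxymethoxy)phenyl]-5,7-di-O-benzylacacetin | COc1ccc(-c2cc(=O)c3c(OCc4ccccc4)c(-c4c(OCOC)cc(OCc5ccccc5)cc4OCOC)c(OCc4ccccc4)cc3o2)cc1 | intermediate
11 | 5-(benzyloxy)-2-(5,7-di-O-benzylacacetin-6-yl)resorcinol | COc1ccc(-c2cc(=O)c3c(OCc4ccccc4)c(-c4c(O)cc(OCc5ccccc5)cc4O)c(OCc4ccccc4)cc3o2)cc1 | intermediate
12 | 5-(benzyloxy)-4-iodo-2-(5,7-di-O-benzylacacetin-6-yl)resorcinol (racemic about the biaryl axis) | COc1ccc(-c2cc(=O)c3c(OCc4ccccc4)c(-c4c(O)cc(OCc5ccccc5)c(I)c4O)c(OCc4ccccc4)cc3o2)cc1 | intermediate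
13 | carbon monoxide | [C-]#[O+] | starting material
14 | 1-(benzyloxy)-4-ethynylbenzene | C#Cc1ccc(OCc2ccccc2)cc1 | starting material
15 | ynone: compound 12 with a 3-[4-(benzyloxy)phenyl]prop-2-ynoyl group in place of iodine (formed in the flask) | COc1ccc(-c2cc(=O)c3c(OCc4ccccc4)c(-c4c(O)cc(OCc5ccccc5)c(C(=O)C#Cc5ccc(OCc6ccccc6)cc5)c4O)c(OCc4ccccc4)cc3o2)cc1 | intermediate
16 | enaminone: (E)-3-(diethylamino)-3-[4-(benzyloxy)phenyl]prop-2-en-1-one adduct of 15 (formed in the flask) | COc1ccc(-c2cc(=O)c3c(OCc4ccccc4)c(-c4c(O)cc(OCc5ccccc5)c(C(=O)/C=C(\c5ccc(OCc6ccccc6)cc5)N(CC)CC)c4O)c(OCc4ccccc4)cc3o2)cc1 | intermediate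
17 | 5,7,5'',4'''-tetra-O-benzyl-7''-O-demethyl derivative of the target (free 7''-OH) | COc1ccc(-c2cc(=O)c3c(OCc4ccccc4)c(-c4c(O)cc(OCc5ccccc5)c5c(=O)cc(-c6ccc(OCc7ccccc7)cc6)oc45)c(OCc4ccccc4)cc3o2)cc1 | intermediate
18 | 5,7,5'',4'''-tetra-O-benzyl derivative of the target | COc1ccc(-c2cc(=O)c3c(OCc4ccccc4)c(-c4c(OC)cc(OCc5ccccc5)c5c(=O)cc(-c6ccc(OCc7ccccc7)cc6)oc45)c(OCc4ccccc4)cc3o2)cc1 | intermediate
19 | CNP0290866.0, 6-[5-hydroxy-2-(4-hydroxyphenyl)-7-methoxy-4-oxo-4H-chromen-8-yl]-5,7-dihydroxy-2-(4-methoxyphenyl)-4H-chromen-4-one | COc1ccc(-c2cc(=O)c3c(O)c(-c4c(OC)cc(O)c5c(=O)cc(-c6ccc(O)cc6)oc45)c(O)cc3o2)cc1 | target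

**Step count**
Total steps: 11. Longest linear sequence: 9 steps (acacetin 1 to target 19 through steps 1–3 and 6–11).

**Steps most likely to fail**

1. Step 9 (carbonylative annulation). The hindered, electron-rich arylpalladium species may be alkynylated before CO inserts, which leads on to five-membered closure. It may also be captured by CO and Et2NH as an amide, or reduced with loss of iodine. The fallback builds ring C of unit 2 by the chalcone route and sets out from 12. Stille coupling with tributyl(1-ethoxyvinyl)stannane (PdCl2(PPh3)2, dioxane, 90 °C) should give the 1-ethoxyvinyl compound F1. Dilute aqueous HCl in THF should hydrolyse it to the ortho-hydroxyacetophenone F2. Claisen–Schmidt condensation with 4-(benzyloxy)benzaldehyde (KOH, EtOH/THF, rt) should give the (E)-2'-hydroxychalcone F3. Oxidative cyclisation with catalytic I2 in DMSO at 120 °C closes the pyranone ring through the only phenol ortho to the ketone. The fallback rejoins the route at 17.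

2. Step 6 (tetra-ortho-substituted Negishi coupling). Transmetalation and reductive elimination at a carbon flanked by four ortho oxygens may be slow, so that protodemetalation of 9 and reductive deiodination of 4 take over; benzylic lithiation of 7 may also erode the zinc reagent. The fallback exchanges the roles of the partners in a Suzuki–Miyaura coupling and sets out from 4 and 7. Miyaura borylation of 4 (PdCl2(dppf), bis(pinacolato)diboron, KOAc, DMSO, 85 °C) should give the flavone-6-boronic pinacol ester F4; boron then sits on the electron-poorer ring, which resists protodeboronation better. Lithiation of 7 (n-BuLi, THF, 0 °C) and quenching with I2 should give 5-(benzyloxy)-2-iodo-1,3-bis(methoxymethoxy)benzene F5. Coupling of F4 with F5 (Pd(OAc)2, SPhos, K3PO4, toluene/H2O, 100 °C) rejoins the route at 10.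

3. Step 8 (mono-iodination). The free resorcinol ring is so activated that a second iodination at the equivalent position may compete with the first, giving di-iodide beside unreacted 11. The fallback iodinates before the phenols are unmasked and sets out from 10. NIS (1.05 equiv, MeCN, 0 °C to rt) should iodinate the tris-ether ring of 10 once, between a MOM ether and the benzyl ether, to give the mono-iodide F6; a second iodination of this more crowded, less activated ring should be slower. Brief treatment with HCl in MeOH/THF at rt then removes both MOM groups and rejoins the route at 12.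

**Further compounds**
F1 | step 9 | 5-(benzyloxy)-4-(1-ethoxyvinyl)-2-(5,7-di-O-benzylacacetin-6-yl)resorcinol | COc1ccc(-c2cc(=O)c3c(OCc4ccccc4)c(-c4c(O)cc(OCc5ccccc5)c(C(=C)OCC)c4O)c(OCc4ccccc4)cc3o2)cc1
F2 | step 9 | 4-acetyl-5-(benzyloxy)-2-(5,7-di-O-benzylacacetin-6-yl)resorcinol | COc1ccc(-c2cc(=O)c3c(OCc4ccccc4)c(-c4c(O)cc(OCc5ccccc5)c(C(C)=O)c4O)c(OCc4ccccc4)cc3o2)cc1
F3 | step 9 | (E)-chalcone from F2 and 4-(benzyloxy)benzaldehyde | COc1ccc(-c2cc(=O)c3c(OCc4ccccc4)c(-c4c(O)cc(OCc5ccccc5)c(C(=O)/C=C/c5ccc(OCc6ccccc6)cc5)c4O)c(OCc4ccccc4)cc3o2)cc1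
F4 | step 6 | 5,7-di-O-benzylacacetin-6-boronic acid pinacol ester | COc1ccc(-c2cc(=O)c3c(OCc4ccccc4)c(B4OC(C)(C)C(C)(C)O4)c(OCc4ccccc4)cc3o2)cc1
F5 | step 6 | 5-(benzyloxy)-2-iodo-1,3-bis(methoxymethoxy)benzene | COCOc1cc(OCc2ccccc2)cc(OCOC)c1I
F6 | step 8 | 6-[4-(benzyloxy)-3-iodo-2,6-bis(methoxymethoxy)phenyl]-5,7-di-O-benzylacacetin | COc1ccc(-c2cc(=O)c3c(OCc4ccccc4)c(-c4c(OCOC)cc(OCc5ccccc5)c(I)c4OCOC)c(OCc4ccccc4)cc3o2)cc1
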